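**Retrosynthetic overview**
1. C1–aryl bond (made first): aryl bromide 1 + crotonyl Weinreb amide 2, through aryllithium 3 and chelate 4, give (E)-enone 5.
2. C3–aryl bond: 5 + arylboronic acid 6 ⇒ (S)-ketone 7 by Rh/(R)-BINAP asymmetric 1,4-arylation (sets C3).
3. C1–H bond (made last): 7 ⇒ target 9, through alkoxyborane 8, by CBS reduction with the (S)-oxazaborolidine (sets C1).
4. No ring is formed; both 2,4,5-trimethoxyphenyl rings are bought intact and no protecting group is used.

Assumption: the target is read as (1R,3S)-1,3-bis(2,4,5-trimethoxyphenyl)butan-1-ol, and 1, 2 and 6 are taken as catalogue compounds.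

**Route**

Step 1
Reactants: 1 1-bromo-2,4,5-trimethoxybenzene; 2 (E)-N-methoxy-N-methylbut-2-enamide
Product: 5 (E)-1-(2,4,5-trimethoxyphenyl)but-2-en-1-one, via aryllithium 3 (not isolated), via tetrahedral lithium chelate 4 (not isolated)
Conditions: n-BuLi (1.05 equiv), THF, −78 °C, 30 min; then 2 (1.2 equiv), −78 to 0 °C, 1 h; poured into cold 1 M HCl
Reagents that add atoms: n-BuLi, [Li]CCCC (supplies the lithium of 3 and 4; no atom of it remains in 5)
Why: Bromine–lithium exchange turns 1 into aryllithium 3, which adds once to the Weinreb amide 2 (Weinreb ketone synthesis) because the five-membered lithium chelate 4 does not collapse until the cold acidic quench, so neither over-addition nor loss of the (E)-geometry occurs and no stereocentre is involved.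

Step 2
Reactants: 5 (E)-1-(2,4,5-trimethoxyphenyl)but-2-en-1-one; 6 (2,4,5-trimethoxyphenyl)boronic acid
Product: 7 (S)-1,3-bis(2,4,5-trimethoxyphenyl)butan-1-one
Conditions: [Rh(OH)((R)-BINAP)]2 (1.5 mol%), 6 (2.5 equiv), degassed 1,4-dioxane/H2O 10:1, 35 °C, 16 h
Reagents that add atoms: none
Why: Hayashi–Miyaura rhodium-catalysed asymmetric conjugate addition: transmetalation of 6 to the hydroxorhodium–(R)-BINAP complex gives an aryl–rhodium species that inserts the (E)-enone on its Cα-re/Cβ-si face (the mirror image of the α-si attack that (S)-BINAP shows with (E)-crotonyl acceptors), which sets C3 as (S), and water protonates the rhodium enolate to release 7 and regenerate the catalyst.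

Step 3
Reactants: 7 (S)-1,3-bis(2,4,5-trimethoxyphenyl)butan-1-one
Product: 9 (1R,3S)-1,3-bis(2,4,5-trimethoxyphenyl)butan-1-ol, via alkoxyborane 8 (not isolated)
Conditions: (S)-Me-CBS [(S)-1-methyl-3,3-diphenyltetrahydro-1H,3H-pyrrolo[1,2-c][1,3,2]oxazaborole] (20 mol%), BH3·SMe2 (1.0 equiv), THF, −20 °C, slow addition of 7; MeOH quench; chromatography on Et3N-deactivated silica
Reagents that add atoms: BH3·SMe2, C[S+](C)[BH3-] (supplies the boron of 8; only hydrogen remains in 9)
Why: Corey–Bakshi–Shibata reduction: the (S)-oxazaborolidine–BH3 complex binds the ketone with the aryl group as the large substituent and delivers hydride to the si face of C1 (the sense that turns acetophenone into (R)-1-phenylethanol), so C1 is set as (R) under reagent control while the non-enolisable C3 centre is untouched, and methanolysis of alkoxyborane 8 frees 9 without acid.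

**Compound list**
1 | 1-bromo-2,4,5-trimethoxybenzene | COc1cc(OC)c(Br)cc1OC | starting material
2 | (E)-N-methoxy-N-methylbut-2-enamide | C/C=C/C(=O)N(C)OC | starting material
3 | (2,4,5-trimethoxyphenyl)lithium | [Li]c1cc(OC)c(OC)cc1OC | intermediate (not isolated)
4 | lithium (E)-1-[methoxy(methyl)amino]-1-(2,4,5-trimethoxyphenyl)but-2-en-1-olate (racemic tetrahedral chelate) | C/C=C/C(O[Li])(N(C)OC)c1cc(OC)c(OC)cc1OC | intermediate (not isolated)
5 | (E)-1-(2,4,5-trimethoxyphenyl)but-2-en-1-one | C/C=C/C(=O)c1cc(OC)c(OC)cc1OC | intermediate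
6 | (2,4,5-trimethoxyphenyl)boronic acid | COc1cc(OC)c(B(O)O)cc1OC | starting material
7 | (S)-1,3-bis(2,4,5-trimethoxyphenyl)butan-1-one | COc1cc(OC)c(C(=O)C[C@H](C)c2cc(OC)c(OC)cc2OC)cc1OC | intermediate
8 | [(1R,3S)-1,3-bis(2,4,5-trimethoxyphenyl)butoxy]borane | COc1cc(OC)c([C@H](OB)C[C@H](C)c2cc(OC)c(OC)cc2OC)cc1OC | intermediate (not isolated)
9 | (1R,3S)-1,3-bis(2,4,5-trimethoxyphenyl)butan-1-ol | COc1cc(OC)c([C@H](O)C[C@H](C)c2cc(OC)c(OC)cc2OC)cc1OC | target

**Totals**
Total step count: 3. Longest linear sequence: 3 steps (1 → 5 → 7 → 9); boronic acid 6 enters as a bought building block.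

**Steps most likely to fail, most risky first**

Step 2. The electron-rich, ortho-substituted boronic acid 6 may protodeboronate faster than it transmetalates, or the ee may be low. The fallback replaces catalyst control by auxiliary control; it sets out from 1 and comes back at 7. (R)-4-Phenyloxazolidin-2-one is acylated with crotonic anhydride (Et3N, LiCl, THF, rt) to give (R)-3-[(E)-but-2-enoyl]-4-phenyloxazolidin-2-one F1. Bromide 1 is converted with Mg turnings in THF into (2,4,5-trimethoxyphenyl)magnesium bromide F2. F2 is added with CuBr·SMe2 (THF/SMe2, −20 °C) to F1; the chelated s-cis imide is attacked on the face anti to the 4-phenyl group. This gives the bromomagnesium (Z)-enolate of the adduct F3, and aqueous NH4Cl then gives (R)-4-phenyl-3-[(S)-3-(2,4,5-trimethoxyphenyl)butanoyl]oxazolidin-2-one F4, whose dr can be raised by crystallisation. Transamidation with MeNH(OMe)·HCl and AlMe3 (CH2Cl2, 0 °C to rt) gives (S)-N-methoxy-N-methyl-3-(2,4,5-trimethoxyphenyl)butanamide F5 and returns the auxiliary. Aryllithium 3, made from 1 and n-BuLi as in step 1, is added at −78 °C to give lithium (3S)-1-[methoxy(methyl)amino]-1,3-bis(2,4,5-trimethoxyphenyl)butan-1-olate F6, which on cold acidic quench gives 7.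

Step 3. Uncatalysed borane reduction or coordination of the ortho-methoxy group may erode the selectivity at C1, and the electron-rich benzylic alcohol can ionise if the work-up turns acidic. The fallback replaces reagent control by diastereomer separation with recycling; it sets out from 7 and comes back at 9. Ketone 7 is reduced with NaBH4 in MeOH at 0 °C to a roughly 1:1 mixture of 9 and its C1 epimer (1S,3S)-1,3-bis(2,4,5-trimethoxyphenyl)butan-1-ol F7. The two diastereomers are separated on Et3N-deactivated silica or by preparative HPLC. F7 is oxidised back to 7 with Dess–Martin periodinane (NaHCO3-buffered CH2Cl2) and reduced again.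

Step 1. The aryllithium may add in conjugate fashion to amide 2 or deprotonate it at the γ-position, and released N,O-dimethylhydroxylamine may add to enone 5. The fallback replaces acylation by addition and oxidation; it sets out from 1 (through 3) and comes back at 5. Aryllithium 3 is added to (E)-crotonaldehyde in THF at −78 °C, where 1,2-addition is clean, to give lithium (E)-1-(2,4,5-trimethoxyphenyl)but-2-en-1-olate F8. Aqueous NH4Cl gives racemic (E)-1-(2,4,5-trimethoxyphenyl)but-2-en-1-ol F9. The crude alcohol is oxidised at once with activated MnO2 in CH2Cl2 at rt to 5.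

**Further compounds**
F1 | step 2 | (R)-3-[(E)-but-2-enoyl]-4-phenyloxazolidin-2-one | C/C=C/C(=O)N1[C@H](c2ccccc2)COC1=O
F2 | step 2 | (2,4,5-trimethoxyphenyl)magnesium bromide | COc1cc(OC)c([Mg]Br)cc1OC
F3 | step 2 | bromomagnesium (Z)-enolate of (R)-4-phenyl-3-[(S)-3-(2,4,5-trimethoxyphenyl)butanoyl]oxazolidin-2-one | C[C@@H](/C=C(\O[Mg]Br)N1[C@H](c2ccccc2)COC1=O)c1cc(OC)c(OC)cc1OC
F4 | step 2 | (R)-4-phenyl-3-[(S)-3-(2,4,5-trimethoxyphenyl)butanoyl]oxazolidin-2-one | C[C@@H](CC(=O)N1[C@H](c2ccccc2)COC1=O)c1cc(OC)c(OC)cc1OC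
F5 | step 2 | (S)-N-methoxy-N-methyl-3-(2,4,5-trimethoxyphenyl)butanamide | C[C@@H](CC(=O)N(C)OC)c1cc(OC)c(OC)cc1OC
F6 | step 2 | lithium (3S)-1-[methoxy(methyl)amino]-1,3-bis(2,4,5-trimethoxyphenyl)butan-1-olate | C[C@@H](CC(O[Li])(N(C)OC)c1cc(OC)c(OC)cc1OC)c1cc(OC)c(OC)cc1OC
F7 | step 3 | (1S,3S)-1,3-bis(2,4,5-trimethoxyphenyl)butan-1-ol | COc1cc(OC)c([C@@H](O)C[C@H](C)c2cc(OC)c(OC)cc2OC)cc1OC
F8 | step 1 | lithium (E)-1-(2,4,5-trimethoxyphenyl)but-2-en-1-olate (racemic) | C/C=C/C(O[Li])c1cc(OC)c(OC)cc1OC
F9 | step 1 | (E)-1-(2,4,5-trimethoxyphenyl)but-2-en-1-ol (racemic) | C/C=C/C(O)c1cc(OC)c(OC)cc1OC
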